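(The earlier runs and the new flask are simulated on assumed constants.)

You asked for a quick number: which of violet and ochre ends with more G after 30 h? The runs and the questions first:

| flask | Q | E | remark | time |
|---|---|---|---|---|
| beta | 0.048 M | 42 µM | run made earlier |  |
| theta | 0.096 M | 42 µM | run made earlier |  |
| violet | 0.054 M | 42 µM |  | 30 h |
| ochre | 0.15 M | 42 µM |  | 30 h |

- beta (time / h: G / %, Q / %): 2.50: 6.5, 61.3; 6.00: 9.2, 37.9; 12.0: 12.7, 20.7; 30.0: 15.2, 7.2
- theta (time / h: G / %, Q / %): 8.00: 7.3, 20.9; 15.0: 9.0, 9.9; 25.0: 9.5, 5.5; 30.0: 9.1, 3.6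

(each reading ± 0.5 percentage points)

1. the winner by amount of G, in percent of the Q charged; "neither" if no more than 2 percentage points parts them (violet / ochre / neither)
2. how much G is there at the end, in percent of the Q charged: violet
3. how much G is there at the end, in percent of the Q charged: ochre



Work with the fraction of Q left, f, and not with what is made. At the last reading, one over f, less 1, divided by the charge, gives 269 M⁻¹ for beta and 279 M⁻¹ for theta. That near agreement is what a second-order loss of Q looks like, so I carry their mean, s = 274 M⁻¹. Writing u for s times the charge, such a curve has a mean fraction left over the run of ln(1 + u)/u.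

Beta then gives G over that mean as 74.5% and theta gives 73.3%, though theta had twice the charge. Their mean, 73.9%, is the catch, the G at the end as a share of the mean fraction of Q left.

Now my own reckoning. Violet has a mean fraction of 18.7%, so G is 13.8%. Ochre has 9.11%, so G is 6.73%. Watch f at the end: it should read near 6.34% in violet and 2.38% in ochre. The forecast, by another route, gives 14.6% and 6.3%: “Violet wins clearly.”

    Q + E → X (k = 17.4 M⁻¹ min⁻¹)
    X → E + G (k = 1.50 min⁻¹)
    G ⇌ D (K = 0.274, k = 8.69 × 10⁻⁴ min⁻¹)
    E + G → E + L (k = 9.71 M⁻¹ min⁻¹)
    2 Q → Z (k = 0.0362 M⁻¹ min⁻¹)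

Violet ends with 13.7% G and ochre with 6.51%, so violet wins, as the forecast said. Divided by their mean fractions, these are catches of 73.3% and 71.5%, against the carried 73.9%. Now take violet with its charge cut to 0.022 M. The same reckoning puts Q at 14.2% and G at 23.9%. That flask holds 11.1% Q and 22.2% G at 30 h.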